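The product comes out of a catalyst round, and the catalyst can be lost on the way, so I count rounds.

    reagent + free catalyst → catalyst intermediate A (k1 = 1200 /M/s)
    catalyst intermediate A ⇌ by-product + catalyst intermediate B (K2 = 0.0737 M, k2 = 108 /s)
    starting material + catalyst intermediate B ⇌ catalyst intermediate C (K3 = 67.7 /M, k3 = 16800 /M/s)
    catalyst intermediate C → free catalyst + product (k4 = 2270 /s)
    starting material + catalyst intermediate B → spent catalyst (k5 = 37.4 /M/s)

starting material 10 mM; reagent 30.0 mM; free catalyst 5.0 µM

* the form that holds most of the catalyst when 5.0% of the starting material are converted (free catalyst / spent catalyst / catalyst intermediate C / catalyst intermediate B / catalyst intermediate A)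
* its share of the catalyst then

1. My bench rule says the catalyst waits in front of its slowest step, the resting state of its working round. Per form and at the charged amounts, uptake of reagent runs at 2200 /min. That is slower than the loss of by-product, the capture of starting material and the release of product, at 6500 /min, 10000 /min and 1.4 × 10⁵ /min. So free catalyst should lead among the working forms.

2. Catalyst intermediate C goes forward at 2270 /s and back at 248 /s, so 90.1% of entries give product.

3. Waits add like time constants in series. I use the charges and set aside the back reaction of by-product. Free catalyst waits 0.0278 s of a round lasting 0.0441 s, which is 63.0% of the working catalyst.

4. Starting material turns catalyst intermediate B either into catalyst intermediate C or into spent catalyst. Starting material stands in both rates, so it drops out. The ratio of the two constants times the forward share gives 405 product molecules per catalyst on average, the catalyst's life in turnovers. At that life, the free catalyst charged carries about 2.02 mM of product.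

5. At the asked conversion the flask has made about 0.500 mM of product, so I reckon 24.7% of the catalyst is spent. I put free catalyst at 47.5%, more than the spent form.

6. The bench rule stops where spent catalyst overtakes free catalyst, at a spent share of 38.7%. With the charges held, I put that at 7.83% conversion, and the asked 5.0% lies below it.

The forecast names free catalyst at 49%, since uptake of the reagent “is the slowest step of the cycle”. My figure is lower, at 47.5%.

The simulation gives free catalyst at 47.4%, with spent catalyst at 24.6%.

In the flask at 0.211 min, catalyst intermediate B passes into catalyst intermediate C 450 times as fast as into spent catalyst, forward rates alone, and that ratio times the forward share 90.1% is the life of 405 turnovers. That life on the 5.0 µM of free catalyst charged is 2.02 mM, and by 2.50 min the flask holds product at 20.2% of the starting material charged, with spent catalyst at >99.9%.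

Its constants were drawn at random within sensible limits.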